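**Plan**

1. Drimane numbering is used (ring A = C1–C5, C10; ring B = C5–C10; C11 = CH2OAr carbon on C9; C12 = exocyclic CH2 on C8). The retrosynthesis cuts, in order: the C3–O ester bond, the C11–O aryl ether bond, the C9–C11 bond (retro-[2,3] shift, which returns the C8=C12 methylene to a C8=C9 bond carrying a C12 ester), one C4–CH3 bond, then C1–C2 and C5–C10 together.
2. What allows the last cut: the C5=C6 double bond is exocyclic to ring A at the ring-fusion carbon C5 and lies between quaternary C10 and the 4,4-dimethyl-3-oxy unit. Rings A and B are therefore the Diels–Alder adduct of a 2-silyloxy vinylallene (C2=C3(OSi)–C4(Me)=C5=C6) and an isopropenyl group (C10=C1), joined through C7–C8=C9.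
3. The open chain is cut at C4–CH3 (SN2' on a propargylic mesylate), at C5–C6 (acylation of an alkynylzinc) and at C8=C9 (Stobbe condensation).
4. Forward: the chain is joined first (steps 1–5), rings A and B arise together in the cycloaddition (step 6), then come C4 methylation, reduction, the C11 carbon by [2,3] shift, the coumarin ether and the ester.
5. Stereochemistry: asymmetric transfer hydrogenation sets the C6 carbinol (reagent control); anti-SN2' passes it to the allene axis; the axis sets C10 in the cycloaddition; C3 (axial hydride delivery) and C9 ([2,3] shift anti to the C10 methyl) follow by substrate control.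

Key step: step 6

Remark: the target is read as 3S,9R,10R (3-acyloxy cis and C9 aryloxymethyl trans to the C10 methyl group); ICH2SnBu3 and Ru[(S,S)-TsDPEN](p-cymene) are taken as purchased reagents.

**Route**

Step 1
Reactants: 1 dimethyl succinate; 2 methacrolein
Product: 5 (3E)-3-(methoxycarbonyl)-5-methylhexa-3,5-dienoic acid, via lithium enolate 3 (not isolated), via paraconate lactone 4 (not isolated)
Conditions: LiN(i-Pr)2 (1.05 equiv), THF, −78 °C; 2, −78 → 0 °C; t-BuOK (1.1 equiv), 0 °C → rt; aq. HCl
Reagents that add atoms: none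
Why: Stobbe condensation run with a preformed lithium enolate so that addition to the enal is 1,2; the aldolate should lactonise onto the distal ester and t-BuOK should open the lactone by E1cB elimination, giving the half-ester with the isopropenyl group cis to the CH2CO2H arm (E), the usual Stobbe outcome.

Step 2
Reactants: 6 but-3-yn-2-one
Product: 7 2-(triisopropylsilyloxy)but-1-en-3-yne
Conditions: i-Pr3SiOTf, Et3N, CH2Cl2, 0 °C
Reagents that add atoms: triisopropylsilyl trifluoromethanesulfonate, CC(C)[Si](OS(=O)(=O)C(F)(F)F)(C(C)C)C(C)C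
Why: Soft enolisation and O-silylation of a methyl ketone with a silyl triflate and an amine; the methyl group is the only enolisable position and the bulky silyl group should make the enol ether robust.

Step 3
Reactants: 5 (3E)-3-(methoxycarbonyl)-5-methylhexa-3,5-dienoic acid; 7 2-(triisopropylsilyloxy)but-1-en-3-yne
Product: 11 methyl (2E)-4-methyl-2-[2-oxo-5-(triisopropylsilyloxy)hex-5-en-3-yn-1-yl]penta-2,4-dienoate, via acid chloride 8 (not isolated), via lithium acetylide 9 (not isolated), via alkynylzinc chloride 10 (not isolated)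
Conditions: 5, (COCl)2, DMF (cat.), CH2Cl2, 0 °C → rt, evaporate; 7, n-BuLi, THF, −78 °C, then ZnCl2, 0 °C; combine with 8, Pd(PPh3)4 (3 mol %), THF, 0 °C → rt
Reagents that add atoms: oxalyl chloride, ClC(=O)C(=O)Cl (chlorine of 8); n-butyllithium, [Li]CCCC (lithium of 9); zinc chloride, Cl[Zn]Cl (zinc and chlorine of 10); none of these atoms remains in 11
Why: Acid chloride formation followed by a Negishi-type acylation of an alkynylzinc under zerovalent palladium catalysis, an amine-free ynone synthesis that should not enolise the C7 methylene or form a ketene.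

Step 4
Reactants: 11 methyl (2E)-4-methyl-2-[2-oxo-5-(triisopropylsilyloxy)hex-5-en-3-yn-1-yl]penta-2,4-dienoate
Product: 12 methyl (2E)-2-[(2S)-2-hydroxy-5-(triisopropylsilyloxy)hex-5-en-3-yn-1-yl]-4-methylpenta-2,4-dienoate
Conditions: Ru[(S,S)-TsDPEN](p-cymene) (2 mol %), i-PrOH, rt
Reagents that add atoms: none
Why: Noyori asymmetric transfer hydrogenation of an alkynyl ketone; the alkyne takes the place of the aryl group in the usual model, so the (S,S) catalyst should give the (S) carbinol under neutral conditions that spare the silyl enol ether and the enolisable ketone.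

Step 5
Reactants: 12 methyl (2E)-2-[(2S)-2-hydroxy-5-(triisopropylsilyloxy)hex-5-en-3-yn-1-yl]-4-methylpenta-2,4-dienoate
Product: 14 methyl (2E)-4-methyl-2-[(aS)-4-methyl-5-(triisopropylsilyloxy)hexa-2,3,5-trien-1-yl]penta-2,4-dienoate, via propargylic mesylate 13 (not isolated)
Conditions: MsCl, Et3N, THF, −40 °C; then MeMgBr, CuBr·SMe2, LiBr, THF, −78 → −40 °C; quick filtration through Et3N-deactivated silica, used at once
Reagents that add atoms: methanesulfonyl chloride, CS(=O)(=O)Cl (mesyl group of 13); methylmagnesium bromide, C[Mg]Br (methyl group on C4 of 14)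
Why: Anti-selective SN2' substitution of a propargylic mesylate by a methylcopper reagent; methyl enters at C4 opposite the leaving group, so the (S) carbinol should be converted into the (aS) allene axis, and a mono-organocopper species should not add to the hindered dienoate at low temperature.

Step 6
Reactants: 14 methyl (2E)-4-methyl-2-[(aS)-4-methyl-5-(triisopropylsilyloxy)hexa-2,3,5-trien-1-yl]penta-2,4-dienoate
Product: 15 methyl (8aR)-5,8a-dimethyl-6-(triisopropylsilyloxy)-3,7,8,8a-tetrahydronaphthalene-2-carboxylate
Conditions: toluene (0.01 M), BHT (cat.), base-washed glassware, 80 °C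
Reagents that add atoms: none
Why: Thermal intramolecular Diels–Alder reaction in which the 2-silyloxy vinylallene (C2=C3–C4=C5, using the inner π bond of the allene) is the diene and the isopropenyl terminus C10=C1 of the dienoate is the dienophile, so that C1–C2 and C5–C10 form in one asynchronous concerted event led by the bond between the nucleophilic diene terminus C2 and the δ-carbon C1 of the dienoate. The closest known reaction type is the intramolecular [4+2] cycloaddition of vinylallenes that carry the alkene on the allene terminus, which is fast because the cumulated bond is strained and the diene terminus C5 has no in-plane substituent. Ring A closes as the new cyclohexene of the [4+2] (six-membered, C3=C4 emerging as the silyl enol ether), and ring B closes at the same time through the C7–C8=C9 tether as a fused six-membered ring whose C5=C6 bond is the surviving outer π bond of the allene, exocyclic to ring A. The only new stereocenter, C10, is controlled by the allene axis: C7 stands perpendicular to the diene plane on one face only, the dienophile can reach C5 only from that face with its methyl endo and C9 exo, so the (aS) axis should be converted into (10R). The step needs periselectivity for the distal alkene and one orientation; the one-carbon distance of C8=C9 from the allene rules that bond out, the tether holds C10 over C5, and the unsubstituted C2H2 terminus excludes the [1,5]-hydrogen shift that otherwise competes in vinylallenes.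

Step 7
Reactants: 15 methyl (8aR)-5,8a-dimethyl-6-(triisopropylsilyloxy)-3,7,8,8a-tetrahydronaphthalene-2-carboxylate
Product: 17 methyl (8aR)-5,5,8a-trimethyl-6-oxo-3,5,6,7,8,8a-hexahydronaphthalene-2-carboxylate, via sulfonium dienolate 16 (not isolated)
Conditions: TASF (1.1 equiv), MeI (5 equiv), THF, −78 → 0 °C
Reagents that add atoms: iodomethane, CI (second methyl group on C4); tris(dimethylamino)sulfonium difluorotrimethylsilicate, CN(C)[S+](N(C)C)N(C)C.C[Si-](C)(C)(F)F (counter-ion of 16 only)
Why: Fluoride-mediated regiospecific alkylation of a silyl enol ether; the naked dienolate should be methylated at its α-carbon C4, the normal site for extended enolates, which creates the 4,4-dimethyl group and leaves C5=C6 out of conjugation without touching the ester.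

Step 8
Reactants: 17 methyl (8aR)-5,5,8a-trimethyl-6-oxo-3,5,6,7,8,8a-hexahydronaphthalene-2-carboxylate
Product: 18 (2S,4aR)-6-(hydroxymethyl)-1,1,4a-trimethyl-1,2,3,4,4a,7-hexahydronaphthalen-2-ol
Conditions: LiAlH4, Et2O, −40 → 0 °C; then H2O
Reagents that add atoms: none
Why: Hydride reduction of both carbonyl groups; hydride should add to the C3 ketone axially from the face opposite the axial C10 and C4 methyl groups to give the equatorial (3S) alcohol cis to the C10 methyl (substrate control), and 1,2-reduction of the enoate gives the primary allylic alcohol.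

Step 9
Reactants: 18 (2S,4aR)-6-(hydroxymethyl)-1,1,4a-trimethyl-1,2,3,4,4a,7-hexahydronaphthalen-2-ol
Product: 19 (2S,4aR)-1,1,4a-trimethyl-6-{[(tributylstannyl)methoxy]methyl}-1,2,3,4,4a,7-hexahydronaphthalen-2-ol
Conditions: KH (1.05 equiv), ICH2SnBu3 (1.1 equiv), THF, 0 °C → rt
Reagents that add atoms: tributyl(iodomethyl)stannane, CCCC[Sn](CCCC)(CCCC)CI
Why: Williamson etherification; the unhindered primary allylic alkoxide should be alkylated much faster than the secondary C3 alkoxide, which is shielded by the adjacent gem-dimethyl group.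

Step 10
Reactants: 19 (2S,4aR)-1,1,4a-trimethyl-6-{[(tributylstannyl)methoxy]methyl}-1,2,3,4,4a,7-hexahydronaphthalen-2-ol
Product: 21 (2S,4aR,5R)-5-(hydroxymethyl)-1,1,4a-trimethyl-6-methylidene-1,2,3,4,4a,5,6,7-octahydronaphthalen-2-ol, via dilithio alkoxymethyl species 20 (not isolated)
Conditions: n-BuLi (2.3 equiv), THF, −78 → −40 °C; then H2O
Reagents that add atoms: n-butyllithium, [Li]CCCC (lithium of 20 only)
Why: Wittig–Still [2,3] sigmatropic rearrangement: tin–lithium exchange gives the α-alkoxymethyllithium, which bonds to C9 through a five-membered envelope transition state while the double bond moves to C8=C12; axial attack anti to the angular C10 methyl, through the ring B half-chair that keeps ring A a chair, should place the CH2OH group trans to that methyl (9R).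

Step 11
Reactants: 21 (2S,4aR,5R)-5-(hydroxymethyl)-1,1,4a-trimethyl-6-methylidene-1,2,3,4,4a,5,6,7-octahydronaphthalen-2-ol; 22 umbelliferone (7-hydroxycoumarin)
Product: 23 7-{[(1R,6S,8aR)-6-hydroxy-5,5,8a-trimethyl-2-methylidene-1,2,3,5,6,7,8,8a-octahydronaphthalen-1-yl]methoxy}-2H-chromen-2-one
Conditions: PPh3, DIAD, THF, 0 °C → rt
Reagents that add atoms: none
Why: Mitsunobu etherification of the primary alcohol with an acidic phenol (pKa about 8); the hindered secondary C3 hydroxyl should not be activated, and no stereocenter is touched.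

Step 12
Reactants: 23 7-{[(1R,6S,8aR)-6-hydroxy-5,5,8a-trimethyl-2-methylidene-1,2,3,5,6,7,8,8a-octahydronaphthalen-1-yl]methoxy}-2H-chromen-2-one; 24 3-hydroxy-3-methylbutanoic acid
Product: 25 (2S,4aR,5R)-1,1,4a-trimethyl-6-methylidene-5-{[(2-oxo-2H-chromen-7-yl)oxy]methyl}-1,2,3,4,4a,5,6,7-octahydronaphthalen-2-yl 3-hydroxy-3-methylbutanoate (CNP0300349.1)
Conditions: DCC, DMAP (cat.), CH2Cl2, 0 °C → rt
Reagents that add atoms: none
Why: Steglich esterification; the tertiary hydroxyl of the acid is too hindered to compete as a nucleophile, and C3 keeps its configuration because its C–O bond is not broken.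

**Compound list**

1 | dimethyl succinate | COC(=O)CCC(=O)OC | starting material
2 | methacrolein (2-methylprop-2-enal) | CC(=C)C=O | starting material
3 | lithium enolate of dimethyl succinate | COC(=O)CC=C(OC)O[Li] | intermediate
4 | methyl 5-oxo-2-(prop-1-en-2-yl)oxolane-3-carboxylate (paraconate lactone, racemic mixture of diastereomers, both centers lost in the same step) | COC(=O)C1CC(=O)OC1C(C)=C | intermediate
5 | (3E)-3-(methoxycarbonyl)-5-methylhexa-3,5-dienoic acid | C=C(C)/C=C(\CC(=O)O)C(=O)OC | intermediate
6 | but-3-yn-2-one | CC(=O)C#C | starting material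
7 | 2-(triisopropylsilyloxy)but-1-en-3-yne | C=C(O[Si](C(C)C)(C(C)C)C(C)C)C#C | intermediate
8 | methyl (2E)-2-(2-chloro-2-oxoethyl)-4-methylpenta-2,4-dienoate (acid chloride of 5) | C=C(C)/C=C(\CC(=O)Cl)C(=O)OC | intermediate
9 | lithium acetylide of 7 | [Li]C#CC(=C)O[Si](C(C)C)(C(C)C)C(C)C | intermediate
10 | [3-(triisopropylsilyloxy)but-3-en-1-yn-1-yl]zinc chloride | Cl[Zn]C#CC(=C)O[Si](C(C)C)(C(C)C)C(C)C | intermediate
11 | methyl (2E)-4-methyl-2-[2-oxo-5-(triisopropylsilyloxy)hex-5-en-3-yn-1-yl]penta-2,4-dienoate | C=C(C)/C=C(\CC(=O)C#CC(=C)O[Si](C(C)C)(C(C)C)C(C)C)C(=O)OC | intermediate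
12 | methyl (2E)-2-[(2S)-2-hydroxy-5-(triisopropylsilyloxy)hex-5-en-3-yn-1-yl]-4-methylpenta-2,4-dienoate | C=C(C)/C=C(\C[C@H](O)C#CC(=C)O[Si](C(C)C)(C(C)C)C(C)C)C(=O)OC | intermediate
13 | (2S)-methanesulfonate of 12 | C=C(C)/C=C(\C[C@H](OS(C)(=O)=O)C#CC(=C)O[Si](C(C)C)(C(C)C)C(C)C)C(=O)OC | intermediate
14 | methyl (2E)-4-methyl-2-[(aS)-4-methyl-5-(triisopropylsilyloxy)hexa-2,3,5-trien-1-yl]penta-2,4-dienoate | C=C(C)/C=C(\CC([H])=[C@@]=C(C)C(=C)O[Si](C(C)C)(C(C)C)C(C)C)C(=O)OC | intermediate
15 | methyl (8aR)-5,8a-dimethyl-6-(triisopropylsilyloxy)-3,7,8,8a-tetrahydronaphthalene-2-carboxylate | COC(=O)C1=C[C@@]2(C)CCC(O[Si](C(C)C)(C(C)C)C(C)C)=C(C)C2=CC1 | intermediate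
16 | tris(dimethylamino)sulfonium dienolate of methyl (8aR)-5,8a-dimethyl-6-oxo-hexahydronaphthalene-2-carboxylate (O-desilylated 15) | CN(C)[S+](N(C)C)N(C)C.COC(=O)C1=C[C@@]2(C)CCC([O-])=C(C)C2=CC1 | intermediate
17 | methyl (8aR)-5,5,8a-trimethyl-6-oxo-3,5,6,7,8,8a-hexahydronaphthalene-2-carboxylate | COC(=O)C1=C[C@@]2(C)CCC(=O)C(C)(C)C2=CC1 | intermediate
18 | (2S,4aR)-6-(hydroxymethyl)-1,1,4a-trimethyl-1,2,3,4,4a,7-hexahydronaphthalen-2-ol | OCC1=C[C@@]2(C)CC[C@H](O)C(C)(C)C2=CC1 | intermediate
19 | (2S,4aR)-1,1,4a-trimethyl-6-{[(tributylstannyl)methoxy]methyl}-1,2,3,4,4a,7-hexahydronaphthalen-2-ol | CCCC[Sn](CCCC)(CCCC)COCC1=C[C@@]2(C)CC[C@H](O)C(C)(C)C2=CC1 | intermediate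
20 | lithium (2S,4aR)-6-[(lithiomethoxy)methyl]-1,1,4a-trimethyl-1,2,3,4,4a,7-hexahydronaphthalen-2-olate | [Li]COCC1=C[C@@]2(C)CC[C@H](O[Li])C(C)(C)C2=CC1 | intermediate
21 | (2S,4aR,5R)-5-(hydroxymethyl)-1,1,4a-trimethyl-6-methylidene-1,2,3,4,4a,5,6,7-octahydronaphthalen-2-ol | C=C1CC=C2C(C)(C)[C@@H](O)CC[C@]2(C)[C@@H]1CO | intermediate
22 | umbelliferone (7-hydroxy-2H-chromen-2-one) | O=c1ccc2ccc(O)cc2o1 | starting material
23 | 7-{[(1R,6S,8aR)-6-hydroxy-5,5,8a-trimethyl-2-methylidene-1,2,3,5,6,7,8,8a-octahydronaphthalen-1-yl]methoxy}-2H-chromen-2-one | C=C1CC=C2C(C)(C)[C@@H](O)CC[C@]2(C)[C@@H]1COc1ccc2ccc(=O)oc2c1 | intermediate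
24 | 3-hydroxy-3-methylbutanoic acid | CC(C)(O)CC(=O)O | starting material
25 | (2S,4aR,5R)-1,1,4a-trimethyl-6-methylidene-5-{[(2-oxo-2H-chromen-7-yl)oxy]methyl}-1,2,3,4,4a,5,6,7-octahydronaphthalen-2-yl 3-hydroxy-3-methylbutanoate | C=C1CC=C2C(C)(C)[C@@H](OC(=O)CC(C)(C)O)CC[C@]2(C)[C@@H]1COc1ccc2ccc(=O)oc2c1 | target

**Step count**

Total: 12 steps. Longest linear sequence: 11 steps (steps 1 and 3–12; step 2 is a one-step branch).

**Steps most likely to fail**

Step 10. The carbanion may not discriminate well between the two faces of C9, because ring B is a nearly flat 1,4-diene at this stage and the bias against the methyl face may be small; a [1,2] shift may also compete. The fallback sets out from 18 and replaces the anionic [2,3] shift by a thermal [3,3] shift, whose later, chair-like transition state should respond more strongly to the preference for the axial bond anti to the angular methyl. Johnson–Claisen rearrangement of the primary allylic alcohol (MeC(OEt)3, EtCO2H cat., xylene, 140 °C) should give the ethyl ester F1 with the two-carbon chain on C9. Saponification (LiOH, aq. THF) gives the acid F2. The extra carbon is then excised by Barton decarboxylative hydroxylation: the thiohydroxamate ester F3 (N-hydroxypyridine-2-thione, DCC) is photolysed under O2 with t-BuSH and the hydroperoxide is reduced with PPh3, which returns to the route at 21.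

Step 6. The cycloaddition may be outrun by hydrolysis or dimerisation of the silyloxy vinylallene, since the ester is twisted out of conjugation with the dienophile in the compact transition state and lends little activation. The fallback sets out from 14 and changes the diene from a neutral silyl enol ether to an oxyanion. TASF in THF at −78 °C removes the silyl group to give the naked 2-oxido vinylallene F4, whose anion-accelerated [4+2] reaction (or stepwise Michael–Michael equivalent) should proceed at low temperature. This gives the dienolate 16 directly, which is methylated in the same flask with MeI, so the fallback rejoins the route at 17.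

Step 5. The γ-hydroxy ester 12 may lactonise onto the C12 ester before or during mesylation, and the substitution may lose anti selectivity or regioselectivity. The fallback sets out from 12 and uses the lactone as the leaving group instead of avoiding it. Deliberate lactonisation (NaH cat., THF, 0 °C) gives the alkylidene butyrolactone F5. The same methylcopper reagent (MeMgBr, CuBr·SMe2, LiBr, THF, −78 °C) should open it in the anti-SN2' sense with the carboxylate departing, giving the allenic acid F6. Esterification with Me3SiCHN2 (toluene/MeOH, 0 °C) returns to the route at 14.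

**Further compounds**

F1 | step 10 | ethyl 2-[(1R,6S,8aR)-6-hydroxy-5,5,8a-trimethyl-2-methylidene-1,2,3,5,6,7,8,8a-octahydronaphthalen-1-yl]acetate | C=C1CC=C2C(C)(C)[C@@H](O)CC[C@]2(C)[C@@H]1CC(=O)OCC
F2 | step 10 | 2-[(1R,6S,8aR)-6-hydroxy-5,5,8a-trimethyl-2-methylidene-1,2,3,5,6,7,8,8a-octahydronaphthalen-1-yl]acetic acid | C=C1CC=C2C(C)(C)[C@@H](O)CC[C@]2(C)[C@@H]1CC(=O)O
F3 | step 10 | 2-thioxopyridin-1(2H)-yl ester of F2 (Barton ester) | C=C1CC=C2C(C)(C)[C@@H](O)CC[C@]2(C)[C@@H]1CC(=O)ON1C=CC=CC1=S
F4 | step 6 | tris(dimethylamino)sulfonium enolate of methyl (2E)-4-methyl-2-[(aS)-4-methyl-5-oxohexa-2,3-dien-1-yl]penta-2,4-dienoate | CN(C)[S+](N(C)C)N(C)C.C=C(C)/C=C(\CC([H])=[C@@]=C(C)C(=C)[O-])C(=O)OC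
F5 | step 5 | (3E,5S)-3-(2-methylprop-2-en-1-ylidene)-5-[3-(triisopropylsilyloxy)but-3-en-1-yn-1-yl]oxolan-2-one | C=C(C)/C=C1\C[C@@H](C#CC(=C)O[Si](C(C)C)(C(C)C)C(C)C)OC1=O
F6 | step 5 | (2E)-4-methyl-2-[(aS)-4-methyl-5-(triisopropylsilyloxy)hexa-2,3,5-trien-1-yl]penta-2,4-dienoic acid | C=C(C)/C=C(\CC([H])=[C@@]=C(C)C(=C)O[Si](C(C)C)(C(C)C)C(C)C)C(=O)O
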